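Both C2–C1' bonds are cut: in each half, C2 of ring C is bonded to the ring B carbon C1' that lies next to the C2'–C2' biaryl axis, so the target falls into one biaryl 2,2'-dianion and two identical ring A–C lactones whose only stereocentre is C3, bought with methyl (R)-glycidate. In one operation the dilithiated hexakis(benzyloxy)biphenyl, made from the 2,2'-dibromide, adds to the lactone carbonyls of two (R)-5,7-bis(benzyloxy)-3-silyloxychroman-2-ones and so joins all thirty skeletal carbons. Ionic hydrogenation then relays C3 to C2, the axial diastereomers are separated, and the protecting groups are removed.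

Key step: step 10

Assumption 1: the line notation of the target is silent on the biaryl axis; natural theasinensin C is taken as the (aR)-atropisomer (its (aS)-partner being theasinensin E), so the names carry the axial descriptor and the SMILES strings do not.
Assumption 2: 3,5-bis(benzyloxy)phenol (6) is taken as a catalogue compound; it is otherwise reached in one step from phloroglucinol and benzyl bromide.

Step 1
Reactants: 1 5-bromo-1,2,3-trimethoxybenzene
Product: 2 1-bromo-2-iodo-3,4,5-trimethoxybenzene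
Conditions: NIS (1.1 equiv), CF3CO2H (cat.), MeCN, rt
Reagents that add atoms: N-iodosuccinimide, O=C1CCC(=O)N1I
Why: Electrophilic aromatic iodination; the two free ring positions are equivalent and each is activated by an ortho and a para methoxy group, so one mono-iodide should form.

Step 2
Reactants: 2 1-bromo-2-iodo-3,4,5-trimethoxybenzene (two molecules)
Product: 3 2,2'-dibromo-4,4',5,5',6,6'-hexamethoxybiphenyl (racemic about the axis)
Conditions: Cu powder (activated, excess), DMF, 150 °C
Reagents that add atoms: none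
Why: Ullmann reductive homocoupling; copper enters the weaker C–I bond well before the C–Br bond, so the biaryl bond should form at the former iodine-bearing carbon with both bromine atoms kept.

Step 3
Reactants: 3 2,2'-dibromo-4,4',5,5',6,6'-hexamethoxybiphenyl
Product: 4 6,6'-dibromobiphenyl-2,2',3,3',4,4'-hexaol
Conditions: BBr3 (8 equiv), CH2Cl2, −78 °C → rt; then H2O
Reagents that add atoms: none
Why: Lewis-acid cleavage of aryl methyl ethers (BBr3 demethylation), to which the aryl bromides and the biaryl bond are inert.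

Step 4
Reactants: 4 6,6'-dibromobiphenyl-2,2',3,3',4,4'-hexaol
Product: 5 2,2'-dibromo-4,4',5,5',6,6'-hexakis(benzyloxy)biphenyl (racemic about the axis)
Conditions: BnBr (7 equiv), K2CO3, Bu4NI (cat.), DMF, 60 °C, under argon
Reagents that add atoms: benzyl bromide, BrCc1ccccc1
Why: Williamson ether synthesis on the six phenoxides; exclusion of air protects the pyrogallol rings until they are fully etherified.

Step 5
Reactants: 6 3,5-bis(benzyloxy)phenol
Product: 7 2-bromo-3,5-bis(benzyloxy)phenol
Conditions: NBS (1.0 equiv), i-Pr2NH (10 mol %), CH2Cl2, −78 → 0 °C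
Reagents that add atoms: N-bromosuccinimide, O=C1CCC(=O)N1Br
Why: Amine-mediated ortho-selective electrophilic bromination of a phenol; the hydrogen-bonded N-bromoamine delivers bromine next to the hydroxyl group and the para position is screened by two benzyloxy groups, so the 2-bromide should predominate and any 4-bromo isomer is removed by chromatography.

Step 6
Reactants: 7 2-bromo-3,5-bis(benzyloxy)phenol
Product: 8 1,5-bis(benzyloxy)-2-bromo-3-(methoxymethoxy)benzene
Conditions: MOMCl, i-Pr2NEt, CH2Cl2, 0 °C → rt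
Reagents that add atoms: chloromethyl methyl ether, COCCl
Why: O-alkylation of the phenol (Williamson-type acetal formation); the methoxymethyl group marks the one oxygen that must later close the lactone, tolerates the organometallic step and cannot migrate to an ortho carbanion as a silyl group would.

Step 7
Reactants: 8 1,5-bis(benzyloxy)-2-bromo-3-(methoxymethoxy)benzene; 9 methyl (R)-glycidate
Product: 12 methyl (2R)-3-[2,4-bis(benzyloxy)-6-(methoxymethoxy)phenyl]-2-hydroxypropanoate, via aryllithium 10 (not isolated), via arylmagnesium bromide 11 (not isolated)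
Conditions: n-BuLi, THF, −78 °C; MgBr2·OEt2; CuI (10 mol %), then 9 (0.8 equiv), −40 → −20 °C; then H2O (pH 7 buffer)
Reagents that add atoms: none
Why: Bromine–lithium exchange, transmetalation and copper-catalysed SN2 opening of the epoxide at its unsubstituted carbon, which at low temperature should outpace addition to the ester; the stereocentre is not touched, so the R configuration of the glycidate is carried over unchanged.

Step 8
Reactants: 12 methyl (2R)-3-[2,4-bis(benzyloxy)-6-(methoxymethoxy)phenyl]-2-hydroxypropanoate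
Product: 14 (3R)-5,7-bis(benzyloxy)-3-hydroxychroman-2-one, via phenolic methyl ester 13 (not isolated)
Conditions: HCl (1.25 M in MeOH), 40 °C; evaporate; PPTS (10 mol %), toluene, 80 °C
Reagents that add atoms: none
Why: Acid methanolysis of the methoxymethyl acetal frees the ortho phenol, and acid-catalysed transesterification (lactonisation) then closes the six-membered aryl lactone as methanol is driven off, without involving C3.

Step 9
Reactants: 14 (3R)-5,7-bis(benzyloxy)-3-hydroxychroman-2-one
Product: 15 (3R)-5,7-bis(benzyloxy)-3-[(tert-butyldimethylsilyl)oxy]chroman-2-one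
Conditions: TBSOTf (1.2 equiv), 2,6-lutidine, CH2Cl2, −20 → 0 °C
Reagents that add atoms: tert-butyldimethylsilyl trifluoromethanesulfonate, CC(C)(C)[Si](C)(C)OS(=O)(=O)C(F)(F)F
Why: Silylation of a secondary alcohol; the hindered, non-nucleophilic base avoids both opening of the reactive aryl lactone and enolisation at C3.

Step 10
Reactants: 5 2,2'-dibromo-4,4',5,5',6,6'-hexakis(benzyloxy)biphenyl; 15 (3R)-5,7-bis(benzyloxy)-3-[(tert-butyldimethylsilyl)oxy]chroman-2-one (two molecules, used in excess)
Product: 18 (2R,2'R)-1,1'-[4,4',5,5',6,6'-hexakis(benzyloxy)biphenyl-2,2'-diyl]bis{3-[2,4-bis(benzyloxy)-6-hydroxyphenyl]-2-[(tert-butyldimethylsilyl)oxy]propan-1-one} (open keto-phenol form of the bis-hemiketal; both axial diastereomers), via dilithiobiaryl 16 (not isolated), via dilithium bis-lactolate 17 (not isolated)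
Conditions: n-BuLi (2.1 equiv), THF, −78 °C, 30 min; cannulate slowly into 15 (2.6 equiv), THF, −78 °C; AcOH/THF, −78 °C
Reagents that add atoms: none
Why: Twofold bromine–lithium exchange turns 5 into the 2,2'-dilithiobiaryl 16, and each C–Li bond attacks the lactone carbonyl C2 of one molecule of 15 to give a lithium lactolate (17), which is protonated cold to the hemiketal and its open keto-phenol tautomer 18. The closest known reaction type is the addition of aryllithiums to silyl-protected sugar lactones on the way to C-aryl glycosides. No ring is closed, because the keto-phenol only equilibrates with the six-membered hemiketal, and no lasting stereocentre is created, because the hemiketal carbon is removed in step 11 and the axis is left as a mixture. The step needs single addition at each carbonyl and capture of the second C–Li site by a second lactone before the first adduct can open to a ketone that this neighbouring site could attack to close a fluorenol; slow inverse addition into an excess of 15 at −78 °C, a cold acidic quench and the shielding of any ketone formed by the ortho-biaryl and the silyloxy group should secure this. Retention at C3 is expected because a weakly basic aryllithium adds to the ester carbonyl faster than it removes the C3 proton, which the tert-butyldimethylsilyl group also screens.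

Step 11
Reactants: 18 bis(keto-phenol) / bis-hemiketal
Product: 19 (aR)-2,2'-bis{(2R,3R)-5,7-bis(benzyloxy)-3-[(tert-butyldimethylsilyl)oxy]chroman-2-yl}-4,4',5,5',6,6'-hexakis(benzyloxy)biphenyl
Conditions: Et3SiH (10 equiv), BF3·OEt2 (4 equiv), CH2Cl2, −78 → −30 °C; silica gel chromatography to separate the axial diastereomers
Reagents that add atoms: none
Why: Ionic hydrogenation of a lactol as in C-aryl glycoside synthesis: BF3·OEt2 ionises each cyclic hemiketal to a C2 oxocarbenium ion in which allylic strain with the C2 aryl group holds the C3 silyloxy group pseudoaxial, so Et3SiH should deliver hydride to the opposite face and set C2 as R with the aryl group cis to the C3 oxygen, while the two axial diastereomers, which differ in shape, are separated on silica.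

Step 12
Reactants: 19 (aR)-bis(silyl ether)
Product: 20 (aR)-2,2'-bis[(2R,3R)-5,7-bis(benzyloxy)-3-hydroxychroman-2-yl]-4,4',5,5',6,6'-hexakis(benzyloxy)biphenyl
Conditions: Bu4NF, AcOH, THF, rt → 40 °C
Reagents that add atoms: none
Why: Fluoride-induced cleavage of the two silyl ethers, driven by the Si–F bond; buffering with acetic acid keeps the medium near neutral, and benzyl ethers, stereocentres and axis are not affected.

Step 13
Reactants: 20 (aR)-decabenzyl diol
Product: 21 theasinensin C, (aR)-2,2'-bis[(2R,3R)-3,5,7-trihydroxychroman-2-yl]biphenyl-4,4',5,5',6,6'-hexaol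
Conditions: H2 (1 atm), Pd(OH)2/C, THF/MeOH, rt; filtration and chromatography under argon
Reagents that add atoms: none
Why: Catalytic hydrogenolysis of the ten benzyl ethers under neutral conditions at room temperature, which should leave the cyclic C2–O1 ether, the 2,3-cis stereocentres and the hindered axis intact, as in the closing step of benzyl-protected catechin syntheses.

Compound list
1 | 5-bromo-1,2,3-trimethoxybenzene | COc1cc(Br)cc(OC)c1OC | starting material
2 | 1-bromo-2-iodo-3,4,5-trimethoxybenzene | COc1cc(Br)c(I)c(OC)c1OC | intermediate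
3 | 2,2'-dibromo-4,4',5,5',6,6'-hexamethoxybiphenyl (racemic about the axis) | COc1cc(Br)c(c(OC)c1OC)-c1c(Br)cc(OC)c(OC)c1OC | intermediate
4 | 6,6'-dibromobiphenyl-2,2',3,3',4,4'-hexaol | Oc1cc(Br)c(c(O)c1O)-c1c(Br)cc(O)c(O)c1O | intermediate
5 | 2,2'-dibromo-4,4',5,5',6,6'-hexakis(benzyloxy)biphenyl (racemic about the axis) | Brc1cc(OCc2ccccc2)c(OCc2ccccc2)c(OCc2ccccc2)c1-c1c(Br)cc(OCc2ccccc2)c(OCc2ccccc2)c1OCc1ccccc1 | intermediate
6 | 3,5-bis(benzyloxy)phenol | Oc1cc(OCc2ccccc2)cc(OCc2ccccc2)c1 | starting material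
7 | 2-bromo-3,5-bis(benzyloxy)phenol | Oc1cc(OCc2ccccc2)cc(OCc2ccccc2)c1Br | intermediate
8 | 1,5-bis(benzyloxy)-2-bromo-3-(methoxymethoxy)benzene | COCOc1cc(OCc2ccccc2)cc(OCc2ccccc2)c1Br | intermediate
9 | methyl (R)-glycidate, methyl (2R)-oxirane-2-carboxylate | COC(=O)[C@H]1CO1 | starting material
10 | [2,4-bis(benzyloxy)-6-(methoxymethoxy)phenyl]lithium | [Li]c1c(OCOC)cc(OCc2ccccc2)cc1OCc1ccccc1 | intermediate
11 | [2,4-bis(benzyloxy)-6-(methoxymethoxy)phenyl]magnesium bromide | Br[Mg]c1c(OCOC)cc(OCc2ccccc2)cc1OCc1ccccc1 | intermediate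
12 | methyl (2R)-3-[2,4-bis(benzyloxy)-6-(methoxymethoxy)phenyl]-2-hydroxypropanoate | COC(=O)[C@H](O)Cc1c(OCOC)cc(OCc2ccccc2)cc1OCc1ccccc1 | intermediate
13 | methyl (2R)-3-[2,4-bis(benzyloxy)-6-hydroxyphenyl]-2-hydroxypropanoate | COC(=O)[C@H](O)Cc1c(O)cc(OCc2ccccc2)cc1OCc1ccccc1 | intermediate
14 | (3R)-5,7-bis(benzyloxy)-3-hydroxychroman-2-one | O=C1Oc2cc(OCc3ccccc3)cc(OCc3ccccc3)c2C[C@H]1O | intermediate
15 | (3R)-5,7-bis(benzyloxy)-3-[(tert-butyldimethylsilyl)oxy]chroman-2-one | O=C1Oc2cc(OCc3ccccc3)cc(OCc3ccccc3)c2C[C@H]1O[Si](C)(C)C(C)(C)C | intermediate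
16 | 2,2'-dilithio-4,4',5,5',6,6'-hexakis(benzyloxy)biphenyl | [Li]c1cc(OCc2ccccc2)c(OCc2ccccc2)c(OCc2ccccc2)c1-c1c([Li])cc(OCc2ccccc2)c(OCc2ccccc2)c1OCc1ccccc1 | intermediate
17 | dilithium bis-lactolate, 2,2'-bis{(3R)-5,7-bis(benzyloxy)-3-[(tert-butyldimethylsilyl)oxy]-2-(lithiooxy)chroman-2-yl}-4,4',5,5',6,6'-hexakis(benzyloxy)biphenyl | [Li]OC1(Oc2cc(OCc3ccccc3)cc(OCc3ccccc3)c2C[C@H]1O[Si](C)(C)C(C)(C)C)c1cc(OCc2ccccc2)c(OCc2ccccc2)c(OCc2ccccc2)c1-c1c(cc(OCc2ccccc2)c(OCc2ccccc2)c1OCc1ccccc1)C1(O[Li])Oc2cc(OCc3ccccc3)cc(OCc3ccccc3)c2C[C@H]1O[Si](C)(C)C(C)(C)C | intermediate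
18 | (2R,2'R)-1,1'-[4,4',5,5',6,6'-hexakis(benzyloxy)biphenyl-2,2'-diyl]bis{3-[2,4-bis(benzyloxy)-6-hydroxyphenyl]-2-[(tert-butyldimethylsilyl)oxy]propan-1-one}, both axial diastereomers, in equilibrium with the bis-hemiketal | O=C([C@H](O[Si](C)(C)C(C)(C)C)Cc1c(O)cc(OCc2ccccc2)cc1OCc1ccccc1)c1cc(OCc2ccccc2)c(OCc2ccccc2)c(OCc2ccccc2)c1-c1c(cc(OCc2ccccc2)c(OCc2ccccc2)c1OCc1ccccc1)C(=O)[C@H](O[Si](C)(C)C(C)(C)C)Cc1c(O)cc(OCc2ccccc2)cc1OCc1ccccc1 | intermediate
19 | (aR)-2,2'-bis{(2R,3R)-5,7-bis(benzyloxy)-3-[(tert-butyldimethylsilyl)oxy]chroman-2-yl}-4,4',5,5',6,6'-hexakis(benzyloxy)biphenyl | c5ccccc5COc1cc(OCc5ccccc5)c2c(c1)O[C@H](c1cc(OCc5ccccc5)c(OCc5ccccc5)c(OCc5ccccc5)c1-c1c([C@H]3Oc4cc(OCc5ccccc5)cc(OCc5ccccc5)c4C[C@H]3O[Si](C)(C)C(C)(C)C)cc(OCc5ccccc5)c(OCc5ccccc5)c1OCc5ccccc5)[C@H](O[Si](C)(C)C(C)(C)C)C2 | intermediate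
20 | (aR)-2,2'-bis[(2R,3R)-5,7-bis(benzyloxy)-3-hydroxychroman-2-yl]-4,4',5,5',6,6'-hexakis(benzyloxy)biphenyl | c5ccccc5COc1cc(OCc5ccccc5)c2c(c1)O[C@H](c1cc(OCc5ccccc5)c(OCc5ccccc5)c(OCc5ccccc5)c1-c1c([C@H]3Oc4cc(OCc5ccccc5)cc(OCc5ccccc5)c4C[C@H]3O)cc(OCc5ccccc5)c(OCc5ccccc5)c1OCc5ccccc5)[C@H](O)C2 | intermediate
21 | theasinensin C, (aR)-2,2'-bis[(2R,3R)-3,5,7-trihydroxychroman-2-yl]biphenyl-4,4',5,5',6,6'-hexaol | Oc1cc(O)c2c(c1)O[C@H](c1cc(O)c(O)c(O)c1-c1c([C@H]3Oc4cc(O)cc(O)c4C[C@H]3O)cc(O)c(O)c1O)[C@H](O)C2 | target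

Total step count: 13. Longest linear sequence: 9 steps (6 → 21, steps 5–13); the biaryl branch (1 → 5) joins at step 10.

Steps most likely to fail

Step 10. What may go wrong: the first lactolate opens to its ketone while the neighbouring C–Li bond is still unreacted, and that bond then attacks the ketone within the molecule (fluorenol ring closure); over-addition and proton abstraction at C3 are further risks. Fallback: the two C2–C1' bonds would be made one after the other. Setting out from 5, exchange of only one bromine (n-BuLi, 1.0 equiv, THF, −78 °C) and addition to 15 should give the mono-adduct, bromo keto-phenol F1. Reduction with Et3SiH/BF3·OEt2 as in step 11 should give the bromo mono-flavan F2, which holds no carbonyl group for a neighbouring aryllithium to attack. A second bromine–lithium exchange on F2 and addition to 15 should give the mono-flavan keto-phenol F3, and its reduction as in step 11 returns to the route at 19.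

Step 11. What may go wrong: poor facial selectivity of hydride transfer to the C2 oxocarbenium ions (2,3-trans units), made worse if BF3·OEt2 strips the silyl ether or the cation loses the C3 proton. Fallback: C2 would be set without a cation. Setting out from 18, reduction of both ketones with BH3·SMe2 and 2-methyl-CBS-oxazaborolidine (the enantiomer that delivers S at the new centres) should give the bis-(1S,2R)-carbinol F4. Here the reagent must override the substrate's own preference, and the free phenols consume extra borane. Twofold Mitsunobu etherification (PPh3, diisopropyl azodicarboxylate, THF, 0 °C), in which each ring A phenol displaces the activated benzylic oxygen with inversion, should then close both rings C as 2,3-cis and return to the route at 19 after separation of the axial diastereomers.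

Step 7. What may go wrong: addition of the hindered arylmagnesium species to the ester carbonyl and bromide opening of the epoxide compete with the copper-mediated attack at the terminal carbon. Fallback: the ester would be taken out of play. Setting out from 9, saponification (KOH, EtOH, 0 °C) should give potassium (R)-glycidate F5. Copper-catalysed opening with arylmagnesium bromide 11 (made from 8 as before) should give, after acidification, the hydroxy acid F6. The conditions of step 8 (HCl/MeOH, then PPTS, toluene) should convert F6 through ester 13 into lactone 14, where the route is rejoined.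

Further compounds
F1 | step 10 | (2R)-1-[2'-bromo-4,4',5,5',6,6'-hexakis(benzyloxy)biphenyl-2-yl]-3-[2,4-bis(benzyloxy)-6-hydroxyphenyl]-2-[(tert-butyldimethylsilyl)oxy]propan-1-one | O=C([C@H](O[Si](C)(C)C(C)(C)C)Cc1c(O)cc(OCc2ccccc2)cc1OCc1ccccc1)c1cc(OCc2ccccc2)c(OCc2ccccc2)c(OCc2ccccc2)c1-c1c(Br)cc(OCc2ccccc2)c(OCc2ccccc2)c1OCc1ccccc1
F2 | step 10 | 2-bromo-2'-{(2R,3R)-5,7-bis(benzyloxy)-3-[(tert-butyldimethylsilyl)oxy]chroman-2-yl}-4,4',5,5',6,6'-hexakis(benzyloxy)biphenyl | Brc1cc(OCc2ccccc2)c(OCc2ccccc2)c(OCc2ccccc2)c1-c1c(cc(OCc2ccccc2)c(OCc2ccccc2)c1OCc1ccccc1)[C@H]1Oc2cc(OCc3ccccc3)cc(OCc3ccccc3)c2C[C@H]1O[Si](C)(C)C(C)(C)C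
F3 | step 10 | (2R)-1-(2'-{(2R,3R)-5,7-bis(benzyloxy)-3-[(tert-butyldimethylsilyl)oxy]chroman-2-yl}-4,4',5,5',6,6'-hexakis(benzyloxy)biphenyl-2-yl)-3-[2,4-bis(benzyloxy)-6-hydroxyphenyl]-2-[(tert-butyldimethylsilyl)oxy]propan-1-one | O=C([C@H](O[Si](C)(C)C(C)(C)C)Cc1c(O)cc(OCc2ccccc2)cc1OCc1ccccc1)c1cc(OCc2ccccc2)c(OCc2ccccc2)c(OCc2ccccc2)c1-c1c(cc(OCc2ccccc2)c(OCc2ccccc2)c1OCc1ccccc1)[C@H]1Oc2cc(OCc3ccccc3)cc(OCc3ccccc3)c2C[C@H]1O[Si](C)(C)C(C)(C)C
F4 | step 11 | (1S,1'S,2R,2'R)-1,1'-[4,4',5,5',6,6'-hexakis(benzyloxy)biphenyl-2,2'-diyl]bis{3-[2,4-bis(benzyloxy)-6-hydroxyphenyl]-2-[(tert-butyldimethylsilyl)oxy]propan-1-ol} | O[C@H]([C@H](O[Si](C)(C)C(C)(C)C)Cc1c(O)cc(OCc2ccccc2)cc1OCc1ccccc1)c1cc(OCc2ccccc2)c(OCc2ccccc2)c(OCc2ccccc2)c1-c1c(cc(OCc2ccccc2)c(OCc2ccccc2)c1OCc1ccccc1)[C@H](O)[C@H](O[Si](C)(C)C(C)(C)C)Cc1c(O)cc(OCc2ccccc2)cc1OCc1ccccc1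
F5 | step 7 | potassium (R)-glycidate | [K+].[O-]C(=O)[C@H]1CO1
F6 | step 7 | (2R)-3-[2,4-bis(benzyloxy)-6-(methoxymethoxy)phenyl]-2-hydroxypropanoic acid | OC(=O)[C@H](O)Cc1c(OCOC)cc(OCc2ccccc2)cc1OCc1ccccc1
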